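## Structural features

The target is built on a cyclohexene, ring A, numbered from C1 (the CH that carries the side chain) through C2 and C3 (the two oxirane carbons, C2 methylated) and C4=C5 (C4 methylated) to C6; the C2–C3 bond is cis-fused to an oxirane. C6 is an all-carbon quaternary centre holding a methyl group and, through a C–C bond to the carbon next to the ring oxygen, a 6-methoxy-3,5-dimethyl-4-pyranone, ring B. The side chain on C1 is an (E)-trisubstituted alkene C7=C8 (C7 methylated) leading to the methyl stereocentre C9 and the ethyl ketone C10. Four stereocentres are contiguous on ring A (C6, C1, C2, C3, two of them fully substituted): the C1 alkenyl group is cis to ring B and to the C2 methyl group and trans to the C6 methyl group and the oxirane oxygen, while C9 stands alone beyond the alkene. The fragile parts are the vinyl oxirane (allylic C3–O bond, opened by acid or in SN2′ fashion), C9 (α to a ketone and allylic, so open to epimerisation and alkene migration under base) and the α-methoxy-γ-pyranone (strong acid, hard nucleophiles). The real difficulty is the crowded C6–C1–C2 triad, above all the quaternary C6 that joins a heteroaryl ring next to the branched C1. The key step uses the fact that C2, C3 and C4 with their two methyl groups and the C3 oxygen are the atoms of pentan-3-one, and C5, C6 and C1 with the side chain those of a 2,4-dienal, so ring A is a Robinson-type Michael–aldol union in which C1 is the only centre a catalyst has to set.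

## Logic of the disconnections

24 is taken back to 23 and 22 without cutting a skeletal bond: the C10 ketone becomes a silyl-protected alcohol. The reason is that C9 next to a ketone would not survive the enolate chemistry on ring A. The gain is a C9 that is configurationally locked until the last step. The demand is a fluoride deprotection and a neutral oxidation that spare the vinyl oxirane.

22 is opened at the C3–O bond of the oxirane to 21, the C3 alcohol is returned to the ketone of 20, and the C2–O bond is cut to reach 19. The oxirane oxygen is thus the hydroxyl of an α-hydroxy ketone, which an enone enolate can provide. The gain is that both oxirane centres are relayed from C1. The demands are oxygenation of C2 anti to the C1 alkenyl group, hydride delivery to C3 from the face of the C2 hydroxyl (trans-diol), and closure with inversion at C3.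

19 is cut at the C6–methyl bond to 18. The methyl group is placed last so that it enters anti to the C1 alkenyl group, which leaves ring B cis to it. The gain is a tertiary C6 whose configuration is irrelevant. The demand is alkylation of a dienolate at its γ-carbon and not at C4 or oxygen.

18 is cut at the bond between C6 and ring B to 12 and 17. This joins a complete ring B to ring A in a convergent step. The gain is that 12 holds only C1 and C2 as ring stereocentres and 17 is achiral. The demand is coupling at the γ-carbon C6 in preference to the α′-carbon C2.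

17 is simplified through 16, 15 and 14 to 13 by cutting the C–Br bond, the O–methyl bond, the lactone C–O bond and the C–C bond to the formyl carbon. The gain is a commercial five-carbon keto ester that supplies all but one carbon of ring B. The demands are O-methylation at the lactone carbonyl oxygen and metalation next to the ring oxygen.

12 is cut at C1–C2 and C4=C5 to 8 and 9 (through 11 and 10). This is the Michael–aldol retron and the only step that needs absolute stereocontrol on ring A. The gain is an open-chain dienal and a keto ester in place of a stereodefined ring. The demands are 1,4-addition, facial control by the catalyst, a single aldol mode, and survival of C9 and the silyl ether. The C2 configuration of 12 is of no consequence, because C2 is re-formed when 20 is made.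

8 is cut at C1=C6 to 5 (with 6, by way of 7), and 5 at C7=C8 to 3 (with 4). Two stabilised-ylide olefinations build the (2E,4E)-diene two carbons at a time. The demands are (E)-selectivity and no epimerisation of C9, which is α to the aldehyde in 3.

3 is taken back through 2 to 1 by cutting the C9–C10 bond. Both halves are the same aldehyde, so one catalytic aldol sets C9 (and C10). The demands are anti- and enantioselectivity and gentle handling of the hydroxy aldehyde.

## Other disconnections considered

Alternative 1: The cut is at C1–C7 and at the C6–methyl bond, so ring A comes from a benzene ring. Forward, the side-chain alkenyllithium A3 would add to the ortho carbon of the chiral aryl oxazoline A2, and the aza-enolate so formed would be methylated at the ipso carbon to give the dearomatised diene A1 without closing a ring.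
- In its favour: A1 holds every ring-A carbon, both ring methyl groups and the C3 oxygen, and sets C1 and the quaternary C6 in one flask with the methyl group trans to the alkenyl group. On this point it is better than the chosen plan, which needs two separate steps at C6 with a regiochemical risk in each. It is also more convergent, since the whole side chain arrives in the key step.
- Against it: such additions are reliable for naphthalenes, whereas a single electron-rich benzene ring is expected to undergo ortho-lithiation at its free C1 or C5 position and to resist loss of aromaticity. A3 must be made from a vinyl halide, a longer preparation than that of 8. The oxazoline on C6 is only a masked carboxyl group, so ring B would have to be built stepwise on a neopentyl centre.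
- Comparison: on structure the plans are equal for the oxirane, which in both comes from a C3 ketone by hydroxylation, reduction and closure. On mechanism the chosen plan rests on a precedented catalytic step, the alternative on a dearomatisation outside its usual scope. On step economy the alternative saves the two C6 steps but pays about five for ring B, so it should be the longer route.

Alternative 2: The cut is at C2–C3 and C3–O, which opens ring A and the oxirane together. Forward, deprotonation of the Z-allylic sulfonium salt A5 would give an ylide at C3 that adds to the C2 methyl ketone, and the alkoxide would then expel the sulfide to give A4.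
- In its favour: the most fragile unit of the target is made late, by base alone and without an oxidant, two rings form in one operation, and only desilylation and oxidation follow. In steps after the key step (two against seven) the alternative is clearly better.
- Against it: all the difficulty moves into A5, an open-chain compound in which C1 and the quaternary, ring-B-bearing C6 must already be set with no ring to relay stereochemistry. C1 in A5 is α to the ketone and allylic, so the ylide-forming base can epimerise it. Allylic sulfonium ylides can also react through the γ-terminus or rearrange by a [2,3]-shift. The face of the ketone that is attacked, which fixes the oxirane trans to the C1 alkenyl group, depends on substrate control that is hard to foresee.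
- Comparison: on structure the two are equal in that both use C1 to direct the ring oxygen. On mechanism the chosen plan is safer, since C1 is set by a catalyst and every later centre is introduced on a ring. On step economy the short endgame is likely to be outweighed by the length of the route to A5.

Alternative 3: The cut is at C1–C6 and C2–C3 in a [4+2] sense. Forward, the 2-pyranone A7 as diene and the α,β-alkene of the dienone A8 as dienophile would combine under Lewis-acid catalysis to the bridged lactone A6.
- In its favour: two C–C bonds, ring A and four stereocentres (C1, C2, C3, C6), both fully substituted ones included, arise in one step, which is better than the chosen key step (one lasting stereocentre). The lactone carbon on C6 emerges cis to the C1 alkenyl group at the oxidation level needed to grow ring B, the lactone oxygen supplies the C3 oxygen, and the C4=C5 alkene forms directly.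
- Against it: 2-pyranones are reluctant dienes and A8 is a trisubstituted, doubly branched dienophile, so forcing conditions and cycloreversion with loss of the carboxyl bridge are to be expected. Regiochemistry rests on the weak polarisation of a dimethylpyranone and endo/exo selectivity is uncertain. The nearest stereocentre of A8 (C9) is too far from the reacting alkene to control the face, so a chiral Lewis acid would be needed. Afterwards the acetyl group on C2 must be turned into oxygen by Baeyer–Villiger oxidation in the presence of two alkenes, C3 must be inverted on oxirane closure, and ring B assembled in about five steps.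
- Comparison: on structure the alternative is the better plan in bonds and stereocentres per step. On the oxirane the two are equal, both closing it by displacement at C3 by the C2 oxygen. On mechanism the chosen plan has one selectivity to secure where the alternative has four at once. On step economy the sequence after the key step should be of similar length or longer for the alternative.

Key step: step 6

Remark on the chemistry: C10 is carried as an (S)-configured triisopropylsilyl ether; its configuration follows from step 1 and is erased by the final oxidation, and triisopropylsilyl is preferred to tert-butyldimethylsilyl because ring closure in step 6 uses TsOH at 80 °C.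

## Route

Step 1
Reactants: 1 propanal (two molecules)
Product: 2 (2S,3S)-3-hydroxy-2-methylpentanal
Conditions: L-proline (10 mol %), DMF, 4 °C
Reagents that add atoms: none
Why: Proline-catalysed direct aldol reaction: the (E)-enamine of one propanal adds to the Re face of a second, acid-activated propanal through a chair transition state, which should give mainly the anti (2S,3S) adduct with C9 and C10 set; the minor syn isomer is expected to differ only at the carbinol carbon (later C10) and is removed by chromatography at 3 or 5.

Step 2
Reactants: 2 (2S,3S)-3-hydroxy-2-methylpentanal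
Product: 3 (2S,3S)-2-methyl-3-(triisopropylsilyloxy)pentanal
Conditions: i-Pr3SiOTf, 2,6-lutidine, CH2Cl2, −78 °C
Reagents that add atoms: triisopropylsilyl trifluoromethanesulfonate, CC(C)[Si](C(C)C)(C(C)C)OS(=O)(=O)C(F)(F)F
Why: Silylation of a secondary alcohol with a silyl triflate and a hindered pyridine base at low temperature should outrun retro-aldol, dehydration and epimerisation of the β-hydroxy aldehyde; the triisopropylsilyl ether is chosen to survive the acid of step 6.

Step 3
Reactants: 3 (2S,3S)-2-methyl-3-(triisopropylsilyloxy)pentanal; 4 2-(triphenylphosphoranylidene)propanal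
Product: 5 (2E,4R,5S)-2,4-dimethyl-5-(triisopropylsilyloxy)hept-2-enal
Conditions: toluene, 90 °C
Reagents that add atoms: none
Why: Wittig olefination with a stabilised formyl ylide forms C7=C8 as the (E)-2-methyl enal; no base is present, so C9 (α to the aldehyde) should not epimerise, and the hindered product enal should not react again.

Step 4
Reactants: 5 (2E,4R,5S)-2,4-dimethyl-5-(triisopropylsilyloxy)hept-2-enal; 6 diethyl [2-(methoxy(methyl)amino)-2-oxoethyl]phosphonate
Product: 7 (2E,4E,6R,7S)-N-methoxy-N,4,6-trimethyl-7-(triisopropylsilyloxy)nona-2,4-dienamide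
Conditions: NaH, THF, 0 °C to rt
Reagents that add atoms: none
Why: Horner–Wadsworth–Emmons olefination with a stabilised phosphonate anion is (E)-selective and forms the C1=C6 alkene; the Weinreb amide is a two-carbon aldehyde equivalent.

Step 5
Reactants: 7 (2E,4E,6R,7S)-N-methoxy-N,4,6-trimethyl-7-(triisopropylsilyloxy)nona-2,4-dienamide
Product: 8 (2E,4E,6R,7S)-4,6-dimethyl-7-(triisopropylsilyloxy)nona-2,4-dienal
Conditions: i-Bu2AlH, THF, −78 °C; aq. KNaC4H4O6
Reagents that add atoms: none
Why: Hydride adds once to the Weinreb amide and the chelated tetrahedral aluminium intermediate collapses to the aldehyde only on work-up, so neither over-reduction nor conjugate reduction is expected.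

Step 6
Reactants: 8 (2E,4E,6R,7S)-4,6-dimethyl-7-(triisopropylsilyloxy)nona-2,4-dienal; 9 tert-butyl 2-methyl-3-oxopentanoate (racemic)
Product: 12 (5R,6S)-2,6-dimethyl-5-[(2E,4R,5S)-4-methyl-5-(triisopropylsilyloxy)hept-2-en-2-yl]cyclohex-2-en-1-one, via Michael adduct 10 (not isolated), via cyclised keto ester 11 (not isolated)
Conditions: (S)-2-[bis(3,5-bis(trifluoromethyl)phenyl)(trimethylsilyloxy)methyl]pyrrolidine (20 mol %), PhCO2H (20 mol %), toluene, rt; then TsOH·H2O (0.5 equiv), toluene, 80 °C
Reagents that add atoms: none
Why: The secondary amine condenses with 8 to an (E,s-trans) iminium ion, the enol of 9 adds through C2 to the β-carbon C1, and hydrolysis of the resulting enamine frees the catalyst and the aldehyde 10; the closest known reaction is the amine-catalysed Michael addition of β-keto esters to enals followed by acid-induced aldol condensation and decarboxylation to 5-substituted cyclohex-2-enones. On heating with TsOH the enol of the ethyl ketone (C4) attacks the aldehyde carbon C5 in a 6-(enolexo)-exo-trig aldol closure of ring A, and dehydration gives the C4=C5 enone 11. The same acid removes the tert-butyl group as 2-methylpropene and the β-keto acid loses carbon dioxide to give 12. C1 is controlled by the catalyst: its diarylsilyloxymethyl group covers one face of the iminium ion, so the (S)-catalyst should direct the nucleophile to the Si face of C1 and give the (R) centre. C2 is controlled thermodynamically: acid-mediated enolisation after decarboxylation leaves the methyl group trans to the alkenyl group, both equatorial. The step needs 1,4- over 1,6-addition, secured by the C7 methyl group and the C9 branch that block C8; a single aldol mode, secured because C2 is quaternary in 10 and only C4 can enolise; and integrity of C9, secured because trienamine formation would need a planar, tetrasubstituted C8=C9 terminus next to the bulky silyl ether. The silyl ether is triisopropylsilyl so that it survives the acid.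

Step 7
Reactants: 13 methyl 2-methyl-3-oxopentanoate
Product: 14 methyl 2,4-dimethyl-3,5-dioxopentanoate
Conditions: NaH, THF, 0 °C; n-BuLi, 0 °C; HCO2Me, −78 °C to rt; aq. HCl
Reagents that add atoms: methyl formate, COC=O
Why: The dianion of the β-keto ester reacts at its more basic γ-carbon (the ethyl CH2) in a Claisen-type formylation, giving the 3,5-dicarbonyl ester that holds all ring-B carbons.

Step 8
Reactants: 14 methyl 2,4-dimethyl-3,5-dioxopentanoate
Product: 15 4-hydroxy-3,5-dimethyl-2H-pyran-2-one
Conditions: DBU, toluene, reflux
Reagents that add atoms: none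
Why: Base-promoted lactonisation of the (Z)-enol oxygen of the formyl group onto the methyl ester (6-exo-trig) gives the 4-hydroxy-2-pyranone, the standard cyclisation of 3,5-dioxo esters.

Step 9
Reactants: 15 4-hydroxy-3,5-dimethyl-2H-pyran-2-one
Product: 16 2-methoxy-3,5-dimethyl-4H-pyran-4-one
Conditions: MeOTf, CH2Cl2, rt; aq. NaHCO3
Reagents that add atoms: methyl trifluoromethanesulfonate, COS(=O)(=O)C(F)(F)F
Why: The hard alkylating agent methylates the neutral 4-hydroxy-2-pyranone on its lactone carbonyl oxygen, and loss of the hydroxyl proton leaves the 2-methoxy-4-pyranone; this is the known regiochemistry for 3,5-dimethyl-4-hydroxy-2-pyranones under neutral conditions.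

Step 10
Reactants: 16 2-methoxy-3,5-dimethyl-4H-pyran-4-one
Product: 17 2-bromo-6-methoxy-3,5-dimethyl-4H-pyran-4-one
Conditions: lithium 2,2,6,6-tetramethylpiperidide, THF, −78 °C; then BrCCl2CCl2Br
Reagents that add atoms: 1,2-dibromo-1,1,2,2-tetrachloroethane, BrC(Cl)(Cl)C(Cl)(Cl)Br
Why: The ring C–H of 16 is its only sp2 C–H and is acidified by the adjacent ring oxygen, so a hindered, non-nucleophilic lithium amide should metalate it (as in the 2-lithiation of chromones and 4-pyranones), and the vinyllithium is brominated by the positive-bromine donor.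

Step 11
Reactants: 12 (5R,6S)-2,6-dimethyl-5-[(2E,4R,5S)-4-methyl-5-(triisopropylsilyloxy)hept-2-en-2-yl]cyclohex-2-en-1-one; 17 2-bromo-6-methoxy-3,5-dimethyl-4H-pyran-4-one
Product: 18 (5R,6S)-4-(6-methoxy-3,5-dimethyl-4-oxo-4H-pyran-2-yl)-2,6-dimethyl-5-[(2E,4R,5S)-4-methyl-5-(triisopropylsilyloxy)hept-2-en-2-yl]cyclohex-2-en-1-one (both C4 epimers)
Conditions: Pd(OAc)2 (5 mol %), 2-dicyclohexylphosphino-2′,4′,6′-triisopropylbiphenyl (10 mol %), Cs2CO3, toluene, 80 °C
Reagents that add atoms: none
Why: Palladium-catalysed γ-arylation of an α,β-unsaturated ketone: zerovalent palladium inserts into the C–Br bond of 17, the extended caesium dienolate of 12 transmetalates, and reductive elimination forms the bond from C6 to ring B, the α-carbon C4 being fully substituted and the γ-product keeping the enone conjugation. C6 forms as both epimers, which converge in step 12.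

Step 12
Reactants: 18 (5R,6S)-4-(6-methoxy-3,5-dimethyl-4-oxo-4H-pyran-2-yl)-2,6-dimethyl-5-[(2E,4R,5S)-4-methyl-5-(triisopropylsilyloxy)hept-2-en-2-yl]cyclohex-2-en-1-one
Product: 19 (4R,5R,6S)-4-(6-methoxy-3,5-dimethyl-4-oxo-4H-pyran-2-yl)-2,4,6-trimethyl-5-[(2E,4R,5S)-4-methyl-5-(triisopropylsilyloxy)hept-2-en-2-yl]cyclohex-2-en-1-one
Conditions: KOt-Bu, THF, −40 °C; then MeI, −40 to 0 °C
Reagents that add atoms: iodomethane, CI
Why: The alkoxide removes the most acidic proton (C6–H, activated by the enone and by ring B), and the dienolate is methylated at C6 in the way 3-substituted Hagemann's esters are alkylated at C-1, the α-carbon being substituted and the γ-carbon carrying an acceptor. MeI approaches anti to the C1 alkenyl group, which sits pseudoaxial to avoid ring B, so the methyl group ends trans to it and ring B cis.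

Step 13
Reactants: 19 (4R,5R,6S)-4-(6-methoxy-3,5-dimethyl-4-oxo-4H-pyran-2-yl)-2,4,6-trimethyl-5-[(2E,4R,5S)-4-methyl-5-(triisopropylsilyloxy)hept-2-en-2-yl]cyclohex-2-en-1-one
Product: 20 (4R,5R,6S)-6-hydroxy-4-(6-methoxy-3,5-dimethyl-4-oxo-4H-pyran-2-yl)-2,4,6-trimethyl-5-[(2E,4R,5S)-4-methyl-5-(triisopropylsilyloxy)hept-2-en-2-yl]cyclohex-2-en-1-one
Conditions: KN(SiMe3)2, THF, −78 °C; then 2-(phenylsulfonyl)-3-phenyloxaziridine, −78 °C; aq. NH4Cl
Reagents that add atoms: 2-(phenylsulfonyl)-3-phenyloxaziridine, O=S(=O)(c1ccccc1)N1OC1c1ccccc1
Why: With C6 quaternary, C2 is the only enolisable position, so the amide base gives the cross-conjugated C2=C3 enolate, which the N-sulfonyloxaziridine oxidises (Davis oxidation) on the face anti to the C1 alkenyl group. This puts the hydroxyl trans and the C2 methyl group cis to the alkenyl group, as the oxirane of the target requires; the C2 configuration from step 6 is erased here.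

Step 14
Reactants: 20 (4R,5R,6S)-6-hydroxy-4-(6-methoxy-3,5-dimethyl-4-oxo-4H-pyran-2-yl)-2,4,6-trimethyl-5-[(2E,4R,5S)-4-methyl-5-(triisopropylsilyloxy)hept-2-en-2-yl]cyclohex-2-en-1-one
Product: 21 (1S,2S,5R,6R)-5-(6-methoxy-3,5-dimethyl-4-oxo-4H-pyran-2-yl)-1,3,5-trimethyl-6-[(2E,4R,5S)-4-methyl-5-(triisopropylsilyloxy)hept-2-en-2-yl]cyclohex-3-ene-1,2-diol
Conditions: Me4NBH(OAc)3, MeCN/AcOH, −20 °C
Reagents that add atoms: none
Why: Hydroxyl-directed reduction: the C2 hydroxyl displaces acetate on boron and hydride is delivered to the C3 carbonyl from the same face, giving the trans-1,2-diol; approach anti to the C2 methyl and C1 alkenyl groups favours the same face. Triacetoxyborohydride reduces the enone only in 1,2-fashion and leaves the vinylogous ester carbonyl of ring B alone.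

Step 15
Reactants: 21 (1S,2S,5R,6R)-5-(6-methoxy-3,5-dimethyl-4-oxo-4H-pyran-2-yl)-1,3,5-trimethyl-6-[(2E,4R,5S)-4-methyl-5-(triisopropylsilyloxy)hept-2-en-2-yl]cyclohex-3-ene-1,2-diol
Product: 22 2-methoxy-3,5-dimethyl-6-[(1R,4R,5R,6S)-2,4,6-trimethyl-5-[(2E,4R,5S)-4-methyl-5-(triisopropylsilyloxy)hept-2-en-2-yl]-7-oxabicyclo[4.1.0]hept-2-en-4-yl]-4H-pyran-4-one
Conditions: NaH, 1-(p-toluenesulfonyl)imidazole, THF, 0 °C to rt
Reagents that add atoms: none
Why: The less hindered secondary (allylic) alkoxide is sulfonylated and the neighbouring tertiary alkoxide displaces the sulfonate at once (3-exo-tet, SN2 with inversion at C3), the one-flask conversion of trans-1,2-diols into oxiranes. The oxirane oxygen thus stays on the face of the C2 oxygen, anti to the C1 alkenyl group.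

Step 16
Reactants: 22 2-methoxy-3,5-dimethyl-6-[(1R,4R,5R,6S)-2,4,6-trimethyl-5-[(2E,4R,5S)-4-methyl-5-(triisopropylsilyloxy)hept-2-en-2-yl]-7-oxabicyclo[4.1.0]hept-2-en-4-yl]-4H-pyran-4-one
Product: 23 2-[(1R,4R,5R,6S)-5-[(2E,4R,5S)-5-hydroxy-4-methylhept-2-en-2-yl]-2,4,6-trimethyl-7-oxabicyclo[4.1.0]hept-2-en-4-yl]-6-methoxy-3,5-dimethyl-4H-pyran-4-one
Conditions: Bu4NF, THF, rt
Reagents that add atoms: none
Why: Fluoride cleaves the Si–O bond under non-acidic conditions that the vinyl oxirane and the methoxypyranone should tolerate.

Step 17
Reactants: 23 2-[(1R,4R,5R,6S)-5-[(2E,4R,5S)-5-hydroxy-4-methylhept-2-en-2-yl]-2,4,6-trimethyl-7-oxabicyclo[4.1.0]hept-2-en-4-yl]-6-methoxy-3,5-dimethyl-4H-pyran-4-one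
Product: 24 2-methoxy-3,5-dimethyl-6-[(1R,4R,5R,6S)-2,4,6-trimethyl-5-[(2E,4R)-4-methyl-5-oxohept-2-en-2-yl]-7-oxabicyclo[4.1.0]hept-2-en-4-yl]-4H-pyran-4-one (CNP0336888.3)
Conditions: Dess–Martin periodinane, NaHCO3, CH2Cl2, 0 °C to rt
Reagents that add atoms: none
Why: Buffered Dess–Martin oxidation of the secondary alcohol is neutral and fast, so C9 (now α to the ketone and allylic) should neither epimerise nor let the alkene move into conjugation.

## Compound list

1 | propanal | CCC=O | starting material
2 | (2S,3S)-3-hydroxy-2-methylpentanal | CC[C@H](O)[C@H](C)C=O | intermediate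
3 | (2S,3S)-2-methyl-3-(triisopropylsilyloxy)pentanal | CC[C@H](O[Si](C(C)C)(C(C)C)C(C)C)[C@H](C)C=O | intermediate
4 | 2-(triphenylphosphoranylidene)propanal | CC(C=O)=P(c1ccccc1)(c1ccccc1)c1ccccc1 | starting material
5 | (2E,4R,5S)-2,4-dimethyl-5-(triisopropylsilyloxy)hept-2-enal | CC[C@H](O[Si](C(C)C)(C(C)C)C(C)C)[C@H](C)/C=C(\C)C=O | intermediate
6 | diethyl [2-(methoxy(methyl)amino)-2-oxoethyl]phosphonate | CCOP(=O)(CC(=O)N(C)OC)OCC | starting material
7 | (2E,4E,6R,7S)-N-methoxy-N,4,6-trimethyl-7-(triisopropylsilyloxy)nona-2,4-dienamide | CC[C@H](O[Si](C(C)C)(C(C)C)C(C)C)[C@H](C)/C=C(\C)/C=C/C(=O)N(C)OC | intermediate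
8 | (2E,4E,6R,7S)-4,6-dimethyl-7-(triisopropylsilyloxy)nona-2,4-dienal | CC[C@H](O[Si](C(C)C)(C(C)C)C(C)C)[C@H](C)/C=C(\C)/C=C/C=O | intermediate
9 | tert-butyl 2-methyl-3-oxopentanoate (racemic) | CCC(=O)C(C)C(=O)OC(C)(C)C | starting material
10 | tert-butyl 2-[(3S,4E,6R,7S)-4,6-dimethyl-1-oxo-7-(triisopropylsilyloxy)non-4-en-3-yl]-2-methyl-3-oxopentanoate (C2 epimers; Michael adduct, not isolated) | CC[C@H](O[Si](C(C)C)(C(C)C)C(C)C)[C@H](C)/C=C(\C)[C@H](CC=O)C(C)(C(=O)OC(C)(C)C)C(=O)CC | intermediate
11 | tert-butyl (6S)-1,3-dimethyl-6-[(2E,4R,5S)-4-methyl-5-(triisopropylsilyloxy)hept-2-en-2-yl]-2-oxocyclohex-3-ene-1-carboxylate (C1 epimers; not isolated) | CC[C@H](O[Si](C(C)C)(C(C)C)C(C)C)[C@H](C)/C=C(\C)[C@@H]1CC=C(C)C(=O)C1(C)C(=O)OC(C)(C)C | intermediate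
12 | (5R,6S)-2,6-dimethyl-5-[(2E,4R,5S)-4-methyl-5-(triisopropylsilyloxy)hept-2-en-2-yl]cyclohex-2-en-1-one | CC[C@H](O[Si](C(C)C)(C(C)C)C(C)C)[C@H](C)/C=C(\C)[C@@H]1CC=C(C)C(=O)[C@H]1C | intermediate
13 | methyl 2-methyl-3-oxopentanoate | CCC(=O)C(C)C(=O)OC | starting material
14 | methyl 2,4-dimethyl-3,5-dioxopentanoate (stereoisomers and enol tautomers) | COC(=O)C(C)C(=O)C(C)C=O | intermediate
15 | 4-hydroxy-3,5-dimethyl-2H-pyran-2-one | CC1=COC(=O)C(C)=C1O | intermediate
16 | 2-methoxy-3,5-dimethyl-4H-pyran-4-one | COc1occ(C)c(=O)c1C | intermediate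
17 | 2-bromo-6-methoxy-3,5-dimethyl-4H-pyran-4-one | COc1oc(Br)c(C)c(=O)c1C | intermediate
18 | (5R,6S)-4-(6-methoxy-3,5-dimethyl-4-oxo-4H-pyran-2-yl)-2,6-dimethyl-5-[(2E,4R,5S)-4-methyl-5-(triisopropylsilyloxy)hept-2-en-2-yl]cyclohex-2-en-1-one (both C4 epimers) | CC[C@H](O[Si](C(C)C)(C(C)C)C(C)C)[C@H](C)/C=C(\C)[C@@H]1C(c2oc(OC)c(C)c(=O)c2C)C=C(C)C(=O)[C@H]1C | intermediate
19 | (4R,5R,6S)-4-(6-methoxy-3,5-dimethyl-4-oxo-4H-pyran-2-yl)-2,4,6-trimethyl-5-[(2E,4R,5S)-4-methyl-5-(triisopropylsilyloxy)hept-2-en-2-yl]cyclohex-2-en-1-one | CC[C@H](O[Si](C(C)C)(C(C)C)C(C)C)[C@H](C)/C=C(\C)[C@@H]1[C@](C)(c2oc(OC)c(C)c(=O)c2C)C=C(C)C(=O)[C@H]1C | intermediate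
20 | (4R,5R,6S)-6-hydroxy-4-(6-methoxy-3,5-dimethyl-4-oxo-4H-pyran-2-yl)-2,4,6-trimethyl-5-[(2E,4R,5S)-4-methyl-5-(triisopropylsilyloxy)hept-2-en-2-yl]cyclohex-2-en-1-one | CC[C@H](O[Si](C(C)C)(C(C)C)C(C)C)[C@H](C)/C=C(\C)[C@@H]1[C@](C)(c2oc(OC)c(C)c(=O)c2C)C=C(C)C(=O)[C@@]1(C)O | intermediate
21 | (1S,2S,5R,6R)-5-(6-methoxy-3,5-dimethyl-4-oxo-4H-pyran-2-yl)-1,3,5-trimethyl-6-[(2E,4R,5S)-4-methyl-5-(triisopropylsilyloxy)hept-2-en-2-yl]cyclohex-3-ene-1,2-diol | CC[C@H](O[Si](C(C)C)(C(C)C)C(C)C)[C@H](C)/C=C(\C)[C@@H]1[C@](C)(c2oc(OC)c(C)c(=O)c2C)C=C(C)[C@H](O)[C@@]1(C)O | intermediate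
22 | 2-methoxy-3,5-dimethyl-6-[(1R,4R,5R,6S)-2,4,6-trimethyl-5-[(2E,4R,5S)-4-methyl-5-(triisopropylsilyloxy)hept-2-en-2-yl]-7-oxabicyclo[4.1.0]hept-2-en-4-yl]-4H-pyran-4-one | CC[C@H](O[Si](C(C)C)(C(C)C)C(C)C)[C@H](C)/C=C(\C)[C@H]1[C@]2(C)O[C@@H]2C(C)=C[C@@]1(C)c1oc(OC)c(C)c(=O)c1C | intermediate
23 | 2-[(1R,4R,5R,6S)-5-[(2E,4R,5S)-5-hydroxy-4-methylhept-2-en-2-yl]-2,4,6-trimethyl-7-oxabicyclo[4.1.0]hept-2-en-4-yl]-6-methoxy-3,5-dimethyl-4H-pyran-4-one | CC[C@H](O)[C@H](C)/C=C(\C)[C@H]1[C@]2(C)O[C@@H]2C(C)=C[C@@]1(C)c1oc(OC)c(C)c(=O)c1C | intermediate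
24 | 2-methoxy-3,5-dimethyl-6-[(1R,4R,5R,6S)-2,4,6-trimethyl-5-[(2E,4R)-4-methyl-5-oxohept-2-en-2-yl]-7-oxabicyclo[4.1.0]hept-2-en-4-yl]-4H-pyran-4-one | CCC(=O)[C@H](C)/C=C(\C)[C@H]1[C@]2(C)O[C@@H]2C(C)=C[C@@]1(C)c1oc(OC)c(C)c(=O)c1C | target

## Step count and least certain steps

Total step count: 17. Longest linear sequence: 13 steps (steps 1–6 and 11–17, from propanal). The ring-B branch (steps 7–10) is 4 steps from methyl 2-methyl-3-oxopentanoate.

Step 6 (key step). What is most likely to go wrong is slow addition of the fully substituted nucleophilic carbon of 9 to the hindered iminium ion, so that reversible trienamine formation erodes C9 or the dienal oligomerises before the C1–C2 bond forms. The sense of induction is assigned from the shielding model and has to be confirmed on the first sample; both catalyst antipodes are available. The fallback introduces the C2 methyl group after the annulation. Setting out from 8, the same two-stage protocol is run with tert-butyl 3-oxopentanoate F1, the unbranched type of keto ester for which this annulation is established, to give (5R)-2-methyl-5-[(2E,4R,5S)-4-methyl-5-(triisopropylsilyloxy)hept-2-en-2-yl]cyclohex-2-en-1-one F2. Kinetic deprotonation of F2 at the α′-carbon with LiN(i-Pr)2 at −78 °C and methylation with MeI, anti to the alkenyl group, brings the route back to 12.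

Step 10. What is most likely to go wrong is ring-opening addition to the pyranone or decomposition of the lithiated ring before bromination, because the ring proton is only weakly acidic. The fallback joins ring B without a halide and without palladium. Dimethyl 3-oxopentanedioate is C-methylated twice (MeI, K2CO3, acetone) to dimethyl 2,4-dimethyl-3-oxopentanedioate F3, cyclised with loss of methanol (polyphosphoric acid) to 4-hydroxy-6-methoxy-3,5-dimethyl-2H-pyran-2-one F4, and O-methylated (MeOTf) to 2,6-dimethoxy-3,5-dimethyl-4H-pyran-4-one F5. The potassium dienolate of 12 (KOt-Bu, THF) is then added to F5 and displaces one methoxy group by conjugate addition–elimination, the way carbon nucleophiles such as organolithium reagents desymmetrise this pyranone; attack through C6 is expected because bonding through the fully substituted C4 to the substituted ring carbon is strongly hindered. This fallback sets out from 12, replaces steps 7 to 11 and comes back to the route at 18.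

Step 11. What is most likely to go wrong is coupling at the α′-carbon C2, whose proton is also available to the base, or a second arylation of the more acidic product. The fallback blocks C2 before the coupling. Setting out from 12, oxidation of its kinetic potassium enolate with the N-sulfonyloxaziridine (as in step 13) gives (5S,6S)-6-hydroxy-2,6-dimethyl-5-[(2E,4R,5S)-4-methyl-5-(triisopropylsilyloxy)hept-2-en-2-yl]cyclohex-2-en-1-one F6, and silylation (Et3SiOTf, 2,6-lutidine) gives its triethylsilyl ether F7, which has no α′-hydrogen. Arylation of F7 with 17 under the conditions of step 11 gives the C6-pyranonyl triethylsilyl ether F8, and methylation as in step 12 gives the C6-methylated triethylsilyl ether F9. Selective removal of the triethylsilyl group (HF·pyridine, pyridine, THF, 0 °C) comes back to the route at 20.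

Step 12. What is most likely to go wrong is methylation at the α-carbon C4 or on the dienolate oxygen in place of C6, the usual bias of extended enolates. The fallback removes the enone during the alkylation. Setting out from 18, 1,2-reduction (NaBH4, CeCl3·7H2O, MeOH, −40 °C; Luche reduction) gives the allylic alcohol F10. Treatment with two equivalents of LiN(i-Pr)2 at −78 °C forms the alkoxide and a carbanion at C6 stabilised only by ring B, which MeI should alkylate on the carbon next to ring B, as in the side-chain alkylation of 2-alkyl-4-pyranones, and anti to the C1 alkenyl group, giving the C6-methylated allylic alcohol F11. Oxidation of F11 with Dess–Martin periodinane comes back to the route at 19.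

## Further compounds

F1 | step 6 | tert-butyl 3-oxopentanoate | CCC(=O)CC(=O)OC(C)(C)C
F2 | step 6 | (5R)-2-methyl-5-[(2E,4R,5S)-4-methyl-5-(triisopropylsilyloxy)hept-2-en-2-yl]cyclohex-2-en-1-one | CC[C@H](O[Si](C(C)C)(C(C)C)C(C)C)[C@H](C)/C=C(\C)[C@@H]1CC=C(C)C(=O)C1
F3 | step 10 | dimethyl 2,4-dimethyl-3-oxopentanedioate | COC(=O)C(C)C(=O)C(C)C(=O)OC
F4 | step 10 | 4-hydroxy-6-methoxy-3,5-dimethyl-2H-pyran-2-one | COC1=C(C)C(O)=C(C)C(=O)O1
F5 | step 10 | 2,6-dimethoxy-3,5-dimethyl-4H-pyran-4-one | COc1oc(OC)c(C)c(=O)c1C
F6 | step 11 | (5S,6S)-6-hydroxy-2,6-dimethyl-5-[(2E,4R,5S)-4-methyl-5-(triisopropylsilyloxy)hept-2-en-2-yl]cyclohex-2-en-1-one | CC[C@H](O[Si](C(C)C)(C(C)C)C(C)C)[C@H](C)/C=C(\C)[C@@H]1CC=C(C)C(=O)[C@@]1(C)O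
F7 | step 11 | triethylsilyl ether of F6 at the C2 hydroxyl | CC[C@H](O[Si](C(C)C)(C(C)C)C(C)C)[C@H](C)/C=C(\C)[C@@H]1CC=C(C)C(=O)[C@@]1(C)O[Si](CC)(CC)CC
F8 | step 11 | C6-(6-methoxy-3,5-dimethyl-4-oxo-4H-pyran-2-yl) derivative of F7 (C6 epimers) | CC[C@H](O[Si](C(C)C)(C(C)C)C(C)C)[C@H](C)/C=C(\C)[C@@H]1C(c2oc(OC)c(C)c(=O)c2C)C=C(C)C(=O)[C@@]1(C)O[Si](CC)(CC)CC
F9 | step 11 | C6-methylated F8, the C2 triethylsilyl ether of 20 | CC[C@H](O[Si](C(C)C)(C(C)C)C(C)C)[C@H](C)/C=C(\C)[C@@H]1[C@](C)(c2oc(OC)c(C)c(=O)c2C)C=C(C)C(=O)[C@@]1(C)O[Si](CC)(CC)CC
F10 | step 12 | C3 allylic alcohol of 18 (C3 and C6 epimers) | CC[C@H](O[Si](C(C)C)(C(C)C)C(C)C)[C@H](C)/C=C(\C)[C@@H]1C(c2oc(OC)c(C)c(=O)c2C)C=C(C)C(O)[C@H]1C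
F11 | step 12 | C3 allylic alcohol of 19 (C3 epimers), methyl on C6 trans to the C1 alkenyl group | CC[C@H](O[Si](C(C)C)(C(C)C)C(C)C)[C@H](C)/C=C(\C)[C@@H]1[C@](C)(c2oc(OC)c(C)c(=O)c2C)C=C(C)C(O)[C@H]1C
A1 | alternative 1 | dearomatised 3-methoxy-2,4,6-trimethylcyclohexa-2,4-diene with the C1 alkenyl and C6 methyl groups trans and the (S)-4-tert-butyloxazolin-2-yl group on C6 | CC[C@H](O[Si](C)(C)C(C)(C)C)[C@H](C)/C=C(\C)[C@H]1C(C)=C(OC)C(C)=C[C@@]1(C)C2=N[C@@H](C(C)(C)C)CO2
A2 | alternative 1 | (S)-4-tert-butyl-2-(4-methoxy-3,5-dimethylphenyl)-4,5-dihydrooxazole | COc1c(C)cc(cc1C)C1=N[C@@H](C(C)(C)C)CO1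
A3 | alternative 1 | side-chain alkenyllithium, lithium on C7 trans to C9, C10 as its (S)-tert-butyldimethylsilyl ether | CC[C@H](O[Si](C)(C)C(C)(C)C)[C@H](C)/C=C(\C)[Li]
A4 | alternative 2 | the target skeleton with C10 as its (S)-tert-butyldimethylsilyl ether | CC[C@H](O[Si](C)(C)C(C)(C)C)[C@H](C)/C=C(\C)[C@H]1[C@]2(C)O[C@@H]2C(C)=C[C@@]1(C)c1oc(OC)c(C)c(=O)c1C
A5 | alternative 2 | open-chain C2 methyl ketone carrying the Z-allylic tetrahydrothiophenium group on C3 (trifluoromethanesulfonate salt) | CC[C@H](O[Si](C)(C)C(C)(C)C)[C@H](C)/C=C(\C)[C@@H](C(C)=O)[C@](C)(c1oc(OC)c(C)c(=O)c1C)/C=C(/C)C[S+]1CCCC1.[O-]S(=O)(=O)C(F)(F)F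
A6 | alternative 3 | 2-oxabicyclo[2.2.2]oct-5-en-3-one with the C1 alkenyl group syn to the lactone bridge and the C2 acetyl group endo | CC[C@H](O[Si](C)(C)C(C)(C)C)[C@H](C)/C=C(\C)[C@H]1[C@](C)(C(C)=O)[C@H]2OC(=O)[C@]1(C)C=C2C
A7 | alternative 3 | 3,5-dimethyl-2H-pyran-2-one | CC1=COC(=O)C(C)=C1
A8 | alternative 3 | (3E,5E,7R,8S)-8-(tert-butyldimethylsilyloxy)-3,5,7-trimethyldeca-3,5-dien-2-one | CC[C@H](O[Si](C)(C)C(C)(C)C)[C@H](C)/C=C(\C)/C=C(\C)C(C)=O
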